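Ring C is cut at O1–C8a, C4–C4a and O1–C2. Ring A bears methoxy groups on C5, C6, C7 and C8, and its other carbons, C8a and C4a, hold O1 and the C4 carbonyl. This is the imprint of mirror-symmetric 3,4,5,6-tetramethoxybenzyne, so regiochemistry is no issue. In one operation the aryne, released by fluoride from a tetramethoxy-2-(trimethylsilyl)phenyl triflate, inserts into the carboxyl C–O bond of the dry cesium salt of 3-(2,4-dimethoxyphenyl)-2,3-dimethoxyacrylic acid. The phenoxide so formed displaces the β-methoxy group and closes ring C. The acid already holds C2, C3, C4, the 3-methoxy group and ring B, so the cascade ends at the target.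

Key step: step 7

Assumption: the tetrasubstituted enol ether (ester, acid, salt and ketone stages) is drawn as the E isomer, with the β-methoxy group on the side of the carboxyl carbon. An E/Z mixture from the O-methylation would be carried on unseparated, because both isomers converge once the β-carbon becomes tetrahedral during ring closure.

Step 1
Reactants: 1 1,2,3,4-tetramethoxybenzene
Product: 4 2,3,4,5-tetramethoxyphenol, via aryllithium 2 (not isolated), via dimethyl arylboronate 3 (not isolated)
Conditions: n-BuLi (1.1 equiv), TMEDA, THF, 0 °C; B(OMe)3, −78 °C to rt; AcOH, 30% aq H2O2, 0 °C to rt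
Reagents that add atoms: hydrogen peroxide, OO
Why: Directed ortho-lithiation beside a terminal methoxy group (the two free ring positions are equivalent), borylation and peroxide-induced boron-to-oxygen aryl shift form a standard one-flask arene hydroxylation, and the acetic acid buffer keeps the oxidation-prone phenol out of alkaline peroxide.

Step 2
Reactants: 4 2,3,4,5-tetramethoxyphenol
Product: 5 2-bromo-3,4,5,6-tetramethoxyphenol
Conditions: NBS (1.0 equiv), dry MeCN, −20 °C to 0 °C, dark
Reagents that add atoms: N-bromosuccinimide, O=C1CCC(=O)N1Br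
Why: Electrophilic aromatic bromination can only strike the single remaining ring C–H, which lies ortho to the hydroxyl group, and one equivalent of NBS in the cold and dark disfavours oxidation of the electron-rich phenol to a quinone.

Step 3
Reactants: 5 2-bromo-3,4,5,6-tetramethoxyphenol
Product: 9 2,3,4,5-tetramethoxy-6-(trimethylsilyl)phenyl trifluoromethanesulfonate, via aryl silyl ether 6 (not isolated), via aryllithium 7 (not isolated), via lithium phenoxide 8 (not isolated)
Conditions: HN(SiMe3)2, THF, reflux, then evaporate under vacuum; n-BuLi (1.1 equiv), THF, −100 to −78 °C; Tf2O (1.2 equiv), −100 to −78 °C; cold aq NaHCO3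
Reagents that add atoms: hexamethyldisilazane, C[Si](C)(C)N[Si](C)(C)C; trifluoromethanesulfonic anhydride, O=S(=O)(OS(=O)(=O)C(F)(F)F)C(F)(F)F
Why: This is the standard entry to ortho-silylaryl triflates, namely O-silylation, bromine–lithium exchange, retro-Brook 1,3-shift of silicon from oxygen to the carbanion (driven by formation of the phenoxide) and O-triflation, a sequence that tolerates methoxy groups flanking both reacting positions.

Step 4
Reactants: 10 2,4-dimethoxybenzoyl chloride; 11 methyl methoxyacetate
Product: 13 methyl 3-(2,4-dimethoxyphenyl)-2-methoxy-3-oxopropanoate (racemic), via lithium enolate 12 (not isolated)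
Conditions: 11 (2.2 equiv), LiN(SiMe3)2 (2.2 equiv), THF, −78 °C; add 10 (1.0 equiv), −78 to −20 °C; aq NH4Cl
Reagents that add atoms: none
Why: This is a crossed Claisen-type C-acylation of a preformed lithium ester enolate in which the acid chloride replaces a sluggish donor-substituted benzoate ester, the only amine present is non-nucleophilic, the second equivalent of enolate stores the product as its enolate against double acylation, and the new C2 stereocentre arises racemic and is erased in step 5.

Step 5
Reactants: 13 methyl 3-(2,4-dimethoxyphenyl)-2-methoxy-3-oxopropanoate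
Product: 14 methyl (E)-3-(2,4-dimethoxyphenyl)-2,3-dimethoxyprop-2-enoate
Conditions: Cs2CO3 (1.5 equiv), Me2SO4 (1.3 equiv), DMF, 0 °C to rt; aq NH3 quench
Reagents that add atoms: dimethyl sulfate, COS(=O)(=O)OC
Why: O-alkylation of the ambident β-keto ester enolate is steered to oxygen by the hard sulfate electrophile, by the loosely paired cesium enolate in a dipolar aprotic solvent and by the fully substituted α-carbon, where methylation would have to build a quaternary centre.

Step 6
Reactants: 14 methyl (E)-3-(2,4-dimethoxyphenyl)-2,3-dimethoxyprop-2-enoate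
Product: 15 (E)-3-(2,4-dimethoxyphenyl)-2,3-dimethoxyprop-2-enoic acid
Conditions: LiOH·H2O (3 equiv), THF/MeOH/H2O, 45 °C; 0 °C, EtOAc, 1 M HCl to pH 4; used at once
Reagents that add atoms: lithium hydroxide, [Li+].[OH-]
Why: Saponification of β-alkoxyacrylate esters to the free acids is established, the aryl and enol methyl ethers are inert to hydroxide, and cold two-phase acidification only to pH 4 avoids the α-protonation that would start enol ether hydrolysis and decarboxylation.

Step 7
Reactants: 15 (E)-3-(2,4-dimethoxyphenyl)-2,3-dimethoxyprop-2-enoic acid; 9 2,3,4,5-tetramethoxy-6-(trimethylsilyl)phenyl trifluoromethanesulfonate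
Product: 20 3,5,6,7,8,2',4'-heptamethoxyflavone [2-(2,4-dimethoxyphenyl)-3,5,6,7,8-pentamethoxy-4H-chromen-4-one], via cesium carboxylate 16 (not isolated), via tetramethoxybenzyne 17 (not isolated), via aryl anion 18 (not isolated), via acyl phenoxide 19 (not isolated)
Conditions: 15, Cs2CO3 (0.5 equiv), MeOH, rt, evaporate, PhMe azeotrope, vacuum; 9 (1.8 equiv), dried CsF (5 equiv), THF, sealed tube, 125 °C; cool, AcOH, 60 °C
Reagents that add atoms: none
Why: Proposed new method: fluoride removes the silyl group of 9 and triflate departs to give aryne 17, the carboxylate oxygen of 16 adds to either aryne carbon (O1–C8a), the neighbouring aryl anion 18 attacks its own ester carbonyl through a four-membered adduct (C4–C4a) that collapses to phenoxide 19, and 19 adds to the β-carbon and expels methoxide (O1–C2). The closest known reaction type is the CsF-induced insertion of arynes into the C–O bond of carboxylic acids, which gives ortho-hydroxyaryl ketones and with cinnamic or arylpropiolic acids runs on to flavanones or flavones, joined to the classical closure of ortho-hydroxyaryl β-alkoxyvinyl ketones to chromones; untested are the addition–elimination ending, the tetrasubstituted acrylate and the fully substituted aryne. Ring C closes 6-endo-trig by addition–elimination, no stereocentre is created, and the alkene geometry of 15 is erased once the β-carbon turns tetrahedral. Site selectivity at the aryne does not arise, because both reactive carbons are flanked by identical methoxy groups and a mirror plane bisects the triple bond. The step does need acyl transfer to outrun protonation and conjugate attack on the β-carbon (which would lead to an isomeric 4-arylcoumarin): the dried cesium salt in THF offers no acidic proton and blocks the thermal decarboxylation to which free β-alkoxyacrylic acids are prone, while the preferred Z conformation of the aryl ester holds the anion next to the carbonyl carbon and away from the donor-deactivated β-carbon. Sparingly soluble CsF meters out the aryne so that 19 cyclises rather than being arylated, the excess of 9 covers aryne lost to liberated methoxide, and the closing warm acetic acid treatment neutralises methoxide and closes any 19 still open, since alkoxide can reopen the pyranone at C2.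

Compound list
1 | 1,2,3,4-tetramethoxybenzene | COc1ccc(OC)c(OC)c1OC | starting material
2 | (2,3,4,5-tetramethoxyphenyl)lithium | [Li]c1cc(OC)c(OC)c(OC)c1OC | intermediate
3 | dimethyl (2,3,4,5-tetramethoxyphenyl)boronate | COB(OC)c1cc(OC)c(OC)c(OC)c1OC | intermediate
4 | 2,3,4,5-tetramethoxyphenol | COc1cc(O)c(OC)c(OC)c1OC | intermediate
5 | 2-bromo-3,4,5,6-tetramethoxyphenol | COc1c(O)c(Br)c(OC)c(OC)c1OC | intermediate
6 | (2-bromo-3,4,5,6-tetramethoxyphenoxy)trimethylsilane | COc1c(O[Si](C)(C)C)c(Br)c(OC)c(OC)c1OC | intermediate
7 | [2,3,4,5-tetramethoxy-6-(trimethylsilyloxy)phenyl]lithium | [Li]c1c(O[Si](C)(C)C)c(OC)c(OC)c(OC)c1OC | intermediate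
8 | lithium 2,3,4,5-tetramethoxy-6-(trimethylsilyl)phenoxide | [Li+].[O-]c1c([Si](C)(C)C)c(OC)c(OC)c(OC)c1OC | intermediate
9 | 2,3,4,5-tetramethoxy-6-(trimethylsilyl)phenyl trifluoromethanesulfonate | COc1c(OC)c(OC)c(OS(=O)(=O)C(F)(F)F)c([Si](C)(C)C)c1OC | intermediate
10 | 2,4-dimethoxybenzoyl chloride | COc1ccc(C(=O)Cl)c(OC)c1 | starting material
11 | methyl methoxyacetate | COCC(=O)OC | starting material
12 | lithium (E)-1,2-dimethoxyethen-1-olate (chelated form, O–Li cis to the C2 methoxy group) | CO/C=C(/OC)[O-].[Li+] | intermediate
13 | methyl 3-(2,4-dimethoxyphenyl)-2-methoxy-3-oxopropanoate (racemic) | COC(C(=O)OC)C(=O)c1ccc(OC)cc1OC | intermediate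
14 | methyl (E)-3-(2,4-dimethoxyphenyl)-2,3-dimethoxyprop-2-enoate | CO/C(c1ccc(OC)cc1OC)=C(/OC)C(=O)OC | intermediate
15 | (E)-3-(2,4-dimethoxyphenyl)-2,3-dimethoxyprop-2-enoic acid | CO/C(c1ccc(OC)cc1OC)=C(/OC)C(=O)O | intermediate
16 | cesium (E)-3-(2,4-dimethoxyphenyl)-2,3-dimethoxyprop-2-enoate | [Cs+].CO/C(c1ccc(OC)cc1OC)=C(/OC)C(=O)[O-] | intermediate
17 | 3,4,5,6-tetramethoxybenzyne | COC1=C(OC)C(OC)=C(OC)C#C1 | intermediate
18 | cesium 2-{[(E)-3-(2,4-dimethoxyphenyl)-2,3-dimethoxyprop-2-enoyl]oxy}-3,4,5,6-tetramethoxybenzen-1-ide | [Cs+].CO/C(c1ccc(OC)cc1OC)=C(/OC)C(=O)Oc1[c-]c(OC)c(OC)c(OC)c1OC | intermediate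
19 | cesium 2-[(E)-3-(2,4-dimethoxyphenyl)-2,3-dimethoxyprop-2-enoyl]-3,4,5,6-tetramethoxyphenoxide | [Cs+].CO/C(c1ccc(OC)cc1OC)=C(/OC)C(=O)c1c([O-])c(OC)c(OC)c(OC)c1OC | intermediate
20 | 3,5,6,7,8,2',4'-heptamethoxyflavone | COc1ccc(-c2oc3c(OC)c(OC)c(OC)c(OC)c3c(=O)c2OC)c(OC)c1 | target

Total step count: 7. Longest linear sequence: 4 steps (steps 1, 2, 3, 7; the acid branch, steps 4, 5, 6, 7, is equally long).

Steps most likely to fail

1. Step 7 (key step, the one labelled step).
- What may go wrong: the aryl anion may be protonated before the acyl shift, so that the sequence stops at plain O-arylation. It may attack the β-carbon instead of the carbonyl group. The aryne may be drained by liberated methoxide. Crowding around the fully substituted aryne may slow carboxylate addition.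
- Fallback: known chemistry without an aryne, setting out from phenol 4 and acid chloride 10 and coming back at target 20. Acylation of 4 at its only free ring carbon with methoxyacetyl chloride and BF3·OEt2 (Friedel–Crafts acylation with Fries shift) should give 1-(2-hydroxy-3,4,5,6-tetramethoxyphenyl)-2-methoxyethan-1-one F1. O-aroylation with 10 in pyridine should give 2-(methoxyacetyl)-3,4,5,6-tetramethoxyphenyl 2,4-dimethoxybenzoate F2. Baker–Venkataraman rearrangement (KOH, pyridine, 50 °C) moves the aroyl group to carbon and should give 1-(2,4-dimethoxyphenyl)-3-(2-hydroxy-3,4,5,6-tetramethoxyphenyl)-2-methoxypropane-1,3-dione F3. Cyclodehydration (cat. H2SO4, AcOH, warm) then closes ring C to 20.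

2. Step 5.
- What may go wrong: the ambident enolate may be methylated at carbon rather than at oxygen.
- Fallback: it sets out from 13 and comes back at 14, and it avoids enolate chemistry altogether. Acid-catalysed ketalisation with HC(OMe)3 (cat. H2SO4, MeOH, reflux) should give methyl 3-(2,4-dimethoxyphenyl)-2,3,3-trimethoxypropanoate F4. This ketal loses methanol on heating with cat. TsOH in toluene with distillation, the usual way from β-keto esters to β-methoxyacrylates. Carbon alkylation is impossible on this path.

3. Step 6.
- What may go wrong: acyl attack on the hindered, donor-deactivated ester may be so slow that hydroxide attacks the β-carbon instead. On acidification, α-protonation may trigger enol ether hydrolysis and loss of CO2.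
- Fallback: it sets out from 10 and comes back at 15, and it frees the acid under neutral conditions. Methoxyacetyl chloride, benzyl alcohol and Et3N give benzyl methoxyacetate F5. Its lithium enolate is acylated with 10 as in step 4 to give benzyl 3-(2,4-dimethoxyphenyl)-2-methoxy-3-oxopropanoate F6. O-methylation as in step 5 gives benzyl (E)-3-(2,4-dimethoxyphenyl)-2,3-dimethoxyprop-2-enoate F7. Hydrogenolysis (H2, 1 atm, Pd/C, EtOAc) should then give 15 after filtration and evaporation, with the tetrasubstituted alkene expected to resist reduction.

Further compounds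
F1 | step 7 | 1-(2-hydroxy-3,4,5,6-tetramethoxyphenyl)-2-methoxyethan-1-one | COCC(=O)c1c(O)c(OC)c(OC)c(OC)c1OC
F2 | step 7 | 2-(methoxyacetyl)-3,4,5,6-tetramethoxyphenyl 2,4-dimethoxybenzoate | COCC(=O)c1c(OC(=O)c2ccc(OC)cc2OC)c(OC)c(OC)c(OC)c1OC
F3 | step 7 | 1-(2,4-dimethoxyphenyl)-3-(2-hydroxy-3,4,5,6-tetramethoxyphenyl)-2-methoxypropane-1,3-dione (racemic) | COC(C(=O)c1ccc(OC)cc1OC)C(=O)c1c(O)c(OC)c(OC)c(OC)c1OC
F4 | step 5 | methyl 3-(2,4-dimethoxyphenyl)-2,3,3-trimethoxypropanoate (racemic) | COC(C(=O)OC)C(OC)(OC)c1ccc(OC)cc1OC
F5 | step 6 | benzyl methoxyacetate | COCC(=O)OCc1ccccc1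
F6 | step 6 | benzyl 3-(2,4-dimethoxyphenyl)-2-methoxy-3-oxopropanoate (racemic) | COC(C(=O)OCc1ccccc1)C(=O)c1ccc(OC)cc1OC
F7 | step 6 | benzyl (E)-3-(2,4-dimethoxyphenyl)-2,3-dimethoxyprop-2-enoate | CO/C(c1ccc(OC)cc1OC)=C(/OC)C(=O)OCc1ccccc1
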